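**Remarks on the chemistry**

- Locants used throughout: ring A C1 carries C7, C3 carries OMe, C4 the phenol oxygen, C5 the diaryl ether oxygen. The side chain is C7 (carbinol), C8 (aryloxy methine) and C9 (CH2OH). Ring B is the para-phenylene of the cinnamoyl unit. The indole keeps its own numbering.
- The descriptors were re-derived from the target SMILES: C7 is R and C8 is S (erythro). The seco aldehyde must be (S), the Mitsunobu partner (R) and the acetonide (R). The planned structures agree with this, so no structural correction is needed.
- Alkaline peroxide (the Dakin reaction proper) needs a free ortho or para hydroxyl, so with the phenol protected the formyl-to-hydroxyl exchange is run as a peracid Baeyer–Villiger oxidation followed by methanolysis.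
- TBS at O9 and SEM at the ring A oxygen are kept: neither chelates, SEM cannot migrate between the two adjacent ring A oxygens, and both leave with fluoride in one final operation without acid.

## Structural features

The target is a 21-membered macrocycle built from three aromatic units: ring A (a 1,3,4,5-tetrasubstituted benzene with 3-OMe, free 4-OH and 5-aryloxy), ring B (the para-phenylene of an (E)-cinnamamide) and the benzo ring of a 5-oxygenated indole (a serotonin unit). They are joined by the diaryl ether ring A C5–O–ring B C4, the secondary (E)-enamide to the tryptamine nitrogen, the alkyl aryl ether C8–O–indole C5 and the C–C bond ring A C1–C7. The only stereocentres, C7 (R, benzylic secondary carbinol) and C8 (S, aryloxy methine carrying the C9 hydroxymethyl group), are adjacent and erythro. Fragile features are the para-hydroxybenzylic alcohol at C7 (quinone methide formation under acid, strong base or heat), the β-aryl ether at C8, the oxidation- and acid-sensitive 5-alkoxyindole with free N–H, and the conjugated E-alkene, which excludes hydrogenolysis. The aromatic pieces and the enamide are easy to assemble. The real difficulty is closing the large ring and fixing the C7/C8 relationship under conditions that an epimerisable α-aryloxy carbonyl unit and two unprotected N–H groups survive. The key step exploits the fact that C7 is both benzylic to ring A C1 and vicinal to the oxygenated stereocentre C8. An aryl-metal at ring A C1 adding to a C7 aldehyde therefore forms the C1–C7 bond, the macrocycle and the C7 configuration (by 1,2-induction from C8) in one operation.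

## Logic of the disconnections

**18 to 16.** The O9–Si bond and the ring A O4–CH2 acetal bond are cut. Both masks are silicon-based, so one fluoride treatment removes them without acid. The skeleton is unchanged, but the phenol and the primary alcohol stay masked through every earlier step. The forward step must release a para-hydroxybenzylic carbinol without heating it long under basic conditions.

**16 to 15.** The ring A C1–C7 bond is cut. This is the only C–C bond joining ring A to the stereodiad, and cutting it opens the 21-membered ring and removes the C7 stereocentre together. It leaves an aryl iodide at C1 and an aldehyde at C7 in 15. The forward step needs an aryl nucleophile that tolerates N–H groups, does not epimerise C8, and adds with Felkin–Anh selectivity under high dilution.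

**15 to 14.** No skeletal bond is cut; C7 is taken back from the aldehyde to the methyl ester oxidation level. The α-aryloxy aldehyde is configurationally labile and is best made immediately before use from a stable ester. The forward step must stop at the aldehyde and leave the enamide untouched.

**14 to 10 and 13.** The C8–O bond to indole C5 is cut. This separates the whole achiral aromatic framework from a three-carbon chiral-pool unit and makes the synthesis convergent. The forward step must form an alkyl aryl ether at a secondary carbon with clean inversion and no elimination.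

**13 to 12 to 11.** The O9–Si bond and then the two acetal C–O bonds are cut, leading back to a commercial enantiopure glycerate acetonide. C8 is therefore bought, not made. The forward steps must silylate the primary hydroxyl selectively and must not touch the stereocentre.

**10 to 8 and 9.** The amide N–C(=O) bond is cut. This gives a commercial amine salt and a cinnamic acid. The forward step must acylate nitrogen in the presence of the unprotected 5-hydroxyl.

**8 to 7.** The Cα=Cβ double bond is cut, the two new carbons coming from a malonate-type C2 donor. This reduces the acid to an aryl aldehyde. The forward step must give the E geometry and tolerate the acetal and the aryl iodide.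

**7 to 5 and 6.** The diaryl ether bond O–ring B C4 is cut. Ring B then comes as a commercial para-fluoro aldehyde whose formyl group both activates the displacement and is the handle for the next step. The forward step needs a ring A phenoxide with only one free hydroxyl and no metal that could touch the iodide.

**5 to 3 to 2 to 1.** The ring A C5–O bond is traced to a C5–formyl bond (oxidative aryl migration), then the O4–CH2 protecting bond and the C1–I bond are cut. This reaches a commercial hydroxy-methoxy-benzaldehyde in which all three oxygen positions are already differentiated. The forward sequence must iodinate para to the free phenol before it is protected, and must oxidise the aldehyde without attacking iodine.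

## Other disconnections considered

**Alternative 1:** The cut removes the two C–C bonds of ring B that flank the carbon bearing the ether oxygen, so ring B is dismantled to a pyrone and an alkyne.

- Forward key step: inverse-electron-demand Diels–Alder reaction of methyl coumalate A1 with the ring A aryl ethynyl ether A2. The nucleophilic terminal alkyne carbon should bond to C6 of A1 and the oxygen-bearing carbon to C3. Decarboxylative aromatisation of the bridged adduct would give the para-aryloxybenzoate A3.
- In its favour: it is metal-free, the polarity match fixes the regiochemistry, and ring A carries its C1 carbon as a masked aldehyde, so no aryl halide is needed.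
- Equal or better: on regiochemical certainty of the diaryl ether the two plans are equal. On freedom from redox metals and metal waste this alternative is the better one.
- Against it: it rebuilds a benzene ring that the chosen plan buys as 6 and attaches in one displacement. A2 is a heat-sensitive ynol ether needing several steps, and the cycloaddition needs heat. The ester of A3 is one carbon short of the cinnamoyl unit.
- Comparison: structurally it solves only the easiest part of the molecule. Neither the macrocycle nor either stereocentre is addressed, so a ring closure and an asymmetric step would still have to be added. Step economy is clearly worse.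

**Alternative 2:** The cut opens indole C3–C3a and N1–C2, so the pyrrole ring and the macrocycle open together to the seco ortho-iodoaniline silylalkyne A4.

- Forward key step: Pd(OAc)2-catalysed Larock heteroannulation. Zerovalent palladium inserts into the aryl–iodine bond, syn-carbopalladation places the triethylsilyl group on the future C2, and C–N reductive elimination would give the 2-silylindole macrocycle A5.
- In its favour: two rings close in one step and the oxidation-prone hydroxyindole is absent until late.
- Equal or better: both stereocentres are set before ring closure, so the cyclisation cannot mis-set them; this is better than the chosen plan. Catalytic palladium in place of excess CrCl2 is also better on waste. On ring size and dilution needs the two are equal.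
- Against it: A4 needs C7 and C8 from separate asymmetric chemistry, with a regio- and stereocontrolled etherification at C8 next to a second secondary hydroxyl. It needs an extra silyl group at O7. The C2 silyl group must be removed afterwards, usually with acid, which threatens the para-oxygenated benzylic position. The cinnamamide alkene could compete as a Heck acceptor.
- Comparison: mechanistically elegant, but the serotonin unit is built and not bought, and the route would be several steps longer than the chosen one.

**Alternative 3:** The cut is the diaryl ether bond O–ring B C4, made last instead of early.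

- Forward key step: intramolecular SNAr. The ring A C5 phenoxide of the seco fluoronitroarene A6 attacks the fluorine-bearing carbon, activated by the ortho nitro group and the para acrylamide. Fluoride loss from the Meisenheimer adduct would give the nitro macrocycle A7.
- In its favour: nitro-activated displacement is among the most dependable diaryl ether macrocyclisations, runs with mild base near room temperature and uses no metal.
- Equal or better: the ring closure itself is more predictable than an organochromium addition, and it carries no burden of stereocontrol; on both points it is the better plan. It needs the same differentiation of the ring A oxygens, so on that point the plans are equal.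
- Against it: the nitro group is not in the target. It must be removed by reduction, diazotisation and reductive dediazoniation, three operations that are hard to reconcile with the conjugated alkene, the nitrosatable indole and the acid-sensitive benzylic carbinol. The unsymmetrical ring B could give atropisomeric mixtures. C7 and C8 again need independent construction.
- Comparison: a safer ring closure is paid for with at least three post-cyclisation steps plus those for the stereodiad. The chosen plan sets C7 during ring closure and ends with one deprotection.

Key step: step 11

## Route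

Step 1
Reactants: 1 o-vanillin (2-hydroxy-3-methoxybenzaldehyde)
Product: 2 2-hydroxy-5-iodo-3-methoxybenzaldehyde
Conditions: NIS (1.05 equiv), DMF, 0 °C to rt, dark
Reagents that add atoms: N-iodosuccinimide, O=C1CCC(=O)N1I
Why: Electrophilic aromatic iodination; the free phenol directs to its para position (C5) because both ortho positions are occupied, so a single regioisomer is expected.

Step 2
Reactants: 2 2-hydroxy-5-iodo-3-methoxybenzaldehyde
Product: 3 5-iodo-3-methoxy-2-{[2-(trimethylsilyl)ethoxy]methoxy}benzaldehyde
Conditions: SEMCl (1.2 equiv), K2CO3 (2 equiv), DMF, 0 °C to rt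
Reagents that add atoms: 2-(trimethylsilyl)ethoxymethyl chloride, C[Si](C)(C)CCOCCl
Why: Williamson-type O-alkylation of the phenoxide by the reactive chloromethyl ether; the resulting acetal is stable to base and peracid and cannot migrate to a neighbouring oxygen.

Step 3
Reactants: 3 5-iodo-3-methoxy-2-{[2-(trimethylsilyl)ethoxy]methoxy}benzaldehyde
Product: 5 5-iodo-3-methoxy-2-{[2-(trimethylsilyl)ethoxy]methoxy}phenol, via aryl formate 4 (not isolated)
Conditions: mCPBA (1.3 equiv), CH2Cl2, 0 °C to rt; aq. Na2S2O3/NaHCO3 wash; then K2CO3 (0.2 equiv), MeOH, rt
Reagents that add atoms: meta-chloroperbenzoic acid, OOC(=O)c1cccc(Cl)c1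
Why: Baeyer–Villiger oxidation (the peracid counterpart of the Dakin reaction); the electron-rich ortho-alkoxyaryl group migrates in the Criegee adduct to give the formate, which mild methanolysis cleaves to the phenol. Neutral peracid at or below rt should not oxidise the aryl iodide.

Step 4
Reactants: 5 5-iodo-3-methoxy-2-{[2-(trimethylsilyl)ethoxy]methoxy}phenol; 6 4-fluorobenzaldehyde
Product: 7 4-(5-iodo-3-methoxy-2-{[2-(trimethylsilyl)ethoxy]methoxy}phenoxy)benzaldehyde
Conditions: K2CO3 (2 equiv), DMF, 110 °C, argon
Reagents that add atoms: none
Why: Nucleophilic aromatic substitution (addition–elimination) of fluoride para to the formyl group by the phenoxide; without copper or palladium the aryl iodide is inert, and the acetal is stable to carbonate.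

Step 5
Reactants: 7 4-(5-iodo-3-methoxy-2-{[2-(trimethylsilyl)ethoxy]methoxy}phenoxy)benzaldehyde
Product: 8 (E)-3-[4-(5-iodo-3-methoxy-2-{[2-(trimethylsilyl)ethoxy]methoxy}phenoxy)phenyl]prop-2-enoic acid
Conditions: malonic acid (2.5 equiv), pyridine, piperidine (0.1 equiv), 90 °C
Reagents that add atoms: malonic acid, OC(=O)CC(=O)O
Why: Knoevenagel–Doebner condensation; the decarboxylative elimination gives the thermodynamically favoured E-cinnamic acid, and the pyridine-buffered medium leaves the acetal intact.

Step 6
Reactants: 8 (E)-3-[4-(5-iodo-3-methoxy-2-{[2-(trimethylsilyl)ethoxy]methoxy}phenoxy)phenyl]prop-2-enoic acid; 9 serotonin hydrochloride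
Product: 10 (E)-N-[2-(5-hydroxy-1H-indol-3-yl)ethyl]-3-[4-(5-iodo-3-methoxy-2-{[2-(trimethylsilyl)ethoxy]methoxy}phenoxy)phenyl]prop-2-enamide
Conditions: EDC·HCl (1.2 equiv), HOBt (1.2 equiv), i-Pr2NEt (2.5 equiv), DMF, 0 °C to rt, argon
Reagents that add atoms: none
Why: Carbodiimide amide coupling through the benzotriazolyl active ester; the primary amine is far more nucleophilic than the phenol or the indole nitrogen, so N-acylation should be selective.

Step 7
Reactants: 11 methyl (R)-2,2-dimethyl-1,3-dioxolane-4-carboxylate
Product: 12 methyl (2R)-2,3-dihydroxypropanoate
Conditions: AcOH–H2O (4:1), 40 °C; toluene azeotrope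
Reagents that add atoms: none
Why: Acid-catalysed acetal hydrolysis; no bond to the stereocentre is broken, so the (R) configuration is kept, and the methyl ester is stable in aqueous acetic acid.

Step 8
Reactants: 12 methyl (2R)-2,3-dihydroxypropanoate
Product: 13 methyl (2R)-3-[(tert-butyldimethylsilyl)oxy]-2-hydroxypropanoate
Conditions: TBSCl (1.05 equiv), imidazole (2 equiv), CH2Cl2, 0 °C
Reagents that add atoms: tert-butyldimethylsilyl chloride, CC(C)(C)[Si](C)(C)Cl
Why: Selective silylation; the primary hydroxyl reacts much faster than the hindered, ester-deactivated secondary one.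

Step 9
Reactants: 10 (E)-N-[2-(5-hydroxy-1H-indol-3-yl)ethyl]-3-[4-(5-iodo-3-methoxy-2-{[2-(trimethylsilyl)ethoxy]methoxy}phenoxy)phenyl]prop-2-enamide; 13 methyl (2R)-3-[(tert-butyldimethylsilyl)oxy]-2-hydroxypropanoate
Product: 14 methyl (2S)-3-[(tert-butyldimethylsilyl)oxy]-2-{[3-(2-{(E)-3-[4-(5-iodo-3-methoxy-2-{[2-(trimethylsilyl)ethoxy]methoxy}phenoxy)phenyl]prop-2-enamido}ethyl)-1H-indol-5-yl]oxy}propanoate
Conditions: PPh3 (1.6 equiv), DIAD (1.6 equiv), 13 (1.5 equiv), THF, 0 °C to rt
Reagents that add atoms: none
Why: Mitsunobu reaction; the 5-hydroxyindole is the only acid of suitable pKa (indole and amide N–H are too weakly acidic) and displaces the oxyphosphonium-activated secondary hydroxyl by SN2 with inversion, turning the (R) carbinol into the (S) aryl ether. The adjacent ester favours SN2 over ionisation.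

Step 10
Reactants: 14 methyl (2S)-3-[(tert-butyldimethylsilyl)oxy]-2-{[3-(2-{(E)-3-[4-(5-iodo-3-methoxy-2-{[2-(trimethylsilyl)ethoxy]methoxy}phenoxy)phenyl]prop-2-enamido}ethyl)-1H-indol-5-yl]oxy}propanoate
Product: 15 (E)-N-{2-[5-({(2S)-1-[(tert-butyldimethylsilyl)oxy]-3-oxopropan-2-yl}oxy)-1H-indol-3-yl]ethyl}-3-[4-(5-iodo-3-methoxy-2-{[2-(trimethylsilyl)ethoxy]methoxy}phenoxy)phenyl]prop-2-enamide (seco iodoarene aldehyde)
Conditions: i-Bu2AlH (3.5 equiv), CH2Cl2, −78 °C; MeOH quench at −78 °C, then aq. potassium sodium tartrate; crude used at once
Reagents that add atoms: none
Why: Partial reduction of an α-aryloxy methyl ester; the aluminium hemiacetal is stabilised at −78 °C by chelation to the C8 aryloxy oxygen and releases the aldehyde only on quench, while the first equivalents are consumed by the amide and indole N–H, whose aluminium salts are inert at this temperature. No acid or base acts on the product, so C8 should stay (S).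

Step 11
Reactants: 15 seco iodoarene (S)-α-aryloxy aldehyde
Product: 16 (7R,8S)-macrocycle with free 7-hydroxyl (21-membered ring of the target; O9 as TBS ether; ring A O4 as SEM ether)
Conditions: CrCl2 (10 equiv), NiCl2 (0.2 equiv), degassed DMF–THF (3:1), syringe-pump addition of 15 to 2 mM final concentration, rt to 40 °C, argon; aq. NH4Cl
Reagents that add atoms: none
Why: CrCl2 reduces NiCl2 to zerovalent nickel, which inserts into the ring A aryl–iodine bond; transmetalation to trivalent chromium gives an arylchromium dichloride that adds to aldehydes but is too weakly basic to deprotonate the indole or amide N–H or the C8–H. The closest known reaction type is the Nozaki–Hiyama–Kishi coupling of aryl and alkenyl iodides with aldehydes, including its use for macrocyclisation. The 21-membered ring closes by intramolecular 1,2-addition of the ring A C1–chromium bond to the C7 carbonyl (exo-trig with respect to C=O), helped by slow addition at high dilution and by the three rigid arenes and the E-enamide, which leave the seco chain few rotatable bonds. C7 is set by 1,2-induction from C8: in the polar Felkin–Anh arrangement the C8–OAr bond lies anti to the incoming aryl group and the silyloxymethyl group sits next to the carbonyl oxygen, which leads to the erythro (7R,8S) carbinol. The step needs non-chelation, which the weakly Lewis-basic aryloxy oxygen, the non-coordinating silyl ether at O9 and the strongly coordinating DMF on chromium should secure. It also needs chemoselectivity, secured because the aryl iodide is the only carbon–halogen bond, CrCl2 does not reduce the cinnamamide at this temperature, and the low nickel loading limits biaryl coupling. The neutral medium prevents epimerisation of the α-aryloxy aldehyde before it reacts.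

Step 12
Reactants: 16 (7R,8S)-macrocycle with free 7-hydroxyl (O9 TBS ether; ring A O4 SEM ether)
Product: 18 CNP0276372.1 (target), via O9-desilylated macrocycle 17 (not isolated)
Conditions: Bu4NF (6 equiv), THF, rt; then DMPU co-solvent, 50 °C; aq. NH4Cl
Reagents that add atoms: none
Why: Fluoride-induced desilylation; the primary TBS ether is cleaved at rt, and on warming fluoride attacks the trimethylsilyl group of the SEM acetal, which fragments with loss of ethene and formaldehyde to the ring A phenoxide. No acid is present, so the para-oxygenated benzylic carbinol at C7 and the C8 aryl ether should keep their configuration.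

## Compound list

1 | o-vanillin (2-hydroxy-3-methoxybenzaldehyde) | COc1cccc(C=O)c1O | starting material
2 | 2-hydroxy-5-iodo-3-methoxybenzaldehyde | COc1cc(I)cc(C=O)c1O | intermediate
3 | 5-iodo-3-methoxy-2-{[2-(trimethylsilyl)ethoxy]methoxy}benzaldehyde | COc1cc(I)cc(C=O)c1OCOCC[Si](C)(C)C | intermediate
4 | 5-iodo-3-methoxy-2-{[2-(trimethylsilyl)ethoxy]methoxy}phenyl formate (formed in the flask) | COc1cc(I)cc(OC=O)c1OCOCC[Si](C)(C)C | intermediate
5 | 5-iodo-3-methoxy-2-{[2-(trimethylsilyl)ethoxy]methoxy}phenol | COc1cc(I)cc(O)c1OCOCC[Si](C)(C)C | intermediate
6 | 4-fluorobenzaldehyde | O=Cc1ccc(F)cc1 | starting material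
7 | 4-(5-iodo-3-methoxy-2-{[2-(trimethylsilyl)ethoxy]methoxy}phenoxy)benzaldehyde | COc1cc(I)cc(Oc2ccc(C=O)cc2)c1OCOCC[Si](C)(C)C | intermediate
8 | (E)-3-[4-(5-iodo-3-methoxy-2-{[2-(trimethylsilyl)ethoxy]methoxy}phenoxy)phenyl]prop-2-enoic acid | COc1cc(I)cc(Oc2ccc(/C=C/C(=O)O)cc2)c1OCOCC[Si](C)(C)C | intermediate
9 | serotonin hydrochloride | Cl.NCCc1c[nH]c2ccc(O)cc12 | starting material
10 | (E)-N-[2-(5-hydroxy-1H-indol-3-yl)ethyl]-3-[4-(5-iodo-3-methoxy-2-{[2-(trimethylsilyl)ethoxy]methoxy}phenoxy)phenyl]prop-2-enamide | COc1cc(I)cc(Oc2ccc(/C=C/C(=O)NCCc3c[nH]c4ccc(O)cc34)cc2)c1OCOCC[Si](C)(C)C | intermediate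
11 | methyl (R)-2,2-dimethyl-1,3-dioxolane-4-carboxylate | COC(=O)[C@H]1COC(C)(C)O1 | starting material
12 | methyl (2R)-2,3-dihydroxypropanoate | COC(=O)[C@H](O)CO | intermediate
13 | methyl (2R)-3-[(tert-butyldimethylsilyl)oxy]-2-hydroxypropanoate | COC(=O)[C@H](O)CO[Si](C)(C)C(C)(C)C | intermediate
14 | methyl (2S)-3-[(tert-butyldimethylsilyl)oxy]-2-{[3-(2-{(E)-3-[4-(5-iodo-3-methoxy-2-{[2-(trimethylsilyl)ethoxy]methoxy}phenoxy)phenyl]prop-2-enamido}ethyl)-1H-indol-5-yl]oxy}propanoate | COC(=O)[C@H](CO[Si](C)(C)C(C)(C)C)Oc1ccc2[nH]cc(CCNC(=O)/C=C/c3ccc(cc3)Oc3cc(I)cc(OC)c3OCOCC[Si](C)(C)C)c2c1 | intermediate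
15 | (E)-N-{2-[5-({(2S)-1-[(tert-butyldimethylsilyl)oxy]-3-oxopropan-2-yl}oxy)-1H-indol-3-yl]ethyl}-3-[4-(5-iodo-3-methoxy-2-{[2-(trimethylsilyl)ethoxy]methoxy}phenoxy)phenyl]prop-2-enamide (seco iodoarene aldehyde) | O=C[C@H](CO[Si](C)(C)C(C)(C)C)Oc1ccc2[nH]cc(CCNC(=O)/C=C/c3ccc(cc3)Oc3cc(I)cc(OC)c3OCOCC[Si](C)(C)C)c2c1 | intermediate
16 | (7R,8S)-macrocycle: 21-membered ring of the target with free 7-OH, O9 as TBS ether and ring A O4 as SEM ether | COc1cc2cc(c1OCOCC[Si](C)(C)C)Oc1ccc(cc1)/C=C/C(=O)NCCc1c[nH]c3ccc(cc13)O[C@@H](CO[Si](C)(C)C(C)(C)C)[C@@H]2O | intermediate
17 | (7R,8S)-macrocycle with free 7-OH and 9-OH, ring A O4 as SEM ether (formed in the flask) | COc1cc2cc(c1OCOCC[Si](C)(C)C)Oc1ccc(cc1)/C=C/C(=O)NCCc1c[nH]c3ccc(cc13)O[C@@H](CO)[C@@H]2O | intermediate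
18 | CNP0276372.1, (7R,8S)-macrocycle with free ring A phenol, 7-OH and 9-OH | COc1cc2cc(c1O)Oc1ccc(cc1)/C=C/C(=O)NCCc1c[nH]c3ccc(cc13)O[C@@H](CO)[C@@H]2O | target

## Step count and least certain steps

Total step count: 12 steps.
Longest linear sequence: 10 steps (steps 1–6 and 9–12, from 1); the side branch from 11 adds steps 7 and 8.

**Step 11 (key step).** The most likely shortfall is incomplete facial selectivity. Oxophilic trivalent chromium may coordinate the C8 aryloxy oxygen, and the conformational demands of the closing ring may override the Felkin–Anh preference. Protodeiodination during a slow ring closure is the main loss channel beside it. Fallback: it sets out from 16 as obtained, together with whatever C7 epimer accompanies it. The whole carbinol fraction is oxidised with Dess–Martin periodinane (NaHCO3 buffer, CH2Cl2, 0 °C) to the macrocyclic (8S) aryl ketone F1. F1 is reduced at once with Zn(BH4)2 in Et2O–THF at −20 °C. Zinc bridging the carbonyl and C8 aryloxy oxygens should direct hydride to the face of the C8 hydrogen and give the erythro carbinol. The fallback returns to the route at 16.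

**Step 10.** The most likely problem is over-reduction to the primary alcohol if the aluminium hemiacetal collapses before the quench. Elimination of silanol or epimerisation of the α-aryloxy-β-silyloxy aldehyde during work-up is the second concern. Fallback: it sets out from 14, which is reduced fully with LiBH4 (THF, 0 °C) to the primary alcohol F2. F2 is oxidised with Dess–Martin periodinane (NaHCO3, CH2Cl2, 0 °C), a neutral oxidation that should not epimerise C8. The fallback returns to the route at 15.

**Step 12.** The most likely problem is slow fragmentation of the aryl SEM acetal, which would expose the phenoxide and benzylic carbinol to warm basic fluoride for a long time and cause decomposition by quinone methide formation. A formaldehyde scavenger can be added but does not change this. Fallback: it sets out from 16, whose SEM group is removed first by Lewis acid (MgBr2·OEt2, Et2O–MeNO2, rt), assisted by chelation to the neighbouring ring A oxygens. This gives the SEM-free O9 silyl ether F3. F3 is desilylated under buffered conditions (HF·pyridine with excess pyridine, THF, 0 °C). The fallback returns to the route at 18.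

**Step 9.** The most likely problem is elimination from the oxyphosphonium intermediate of the β-silyloxy hydroxy ester to an acrylate, together with incomplete conversion if 10 dissolves poorly in THF. Fallback: it sets out from 13, which is converted with Tf2O and 2,6-lutidine (CH2Cl2, −78 °C) into the (2R) triflate F4. F4 is displaced by the phenoxide of 10 (K2CO3, MeCN, −20 to 0 °C) in an SN2 reaction with inversion. The fallback returns to the route at 14.

## Further compounds

F1 | step 11 | (8S)-macrocyclic C7 aryl ketone (O9 TBS ether, ring A O4 SEM ether) | COc1cc2cc(c1OCOCC[Si](C)(C)C)Oc1ccc(cc1)/C=C/C(=O)NCCc1c[nH]c3ccc(cc13)O[C@@H](CO[Si](C)(C)C(C)(C)C)C2=O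
F2 | step 10 | (E)-N-{2-[5-({(2R)-1-[(tert-butyldimethylsilyl)oxy]-3-hydroxypropan-2-yl}oxy)-1H-indol-3-yl]ethyl}-3-[4-(5-iodo-3-methoxy-2-{[2-(trimethylsilyl)ethoxy]methoxy}phenoxy)phenyl]prop-2-enamide | OC[C@H](CO[Si](C)(C)C(C)(C)C)Oc1ccc2[nH]cc(CCNC(=O)/C=C/c3ccc(cc3)Oc3cc(I)cc(OC)c3OCOCC[Si](C)(C)C)c2c1
F3 | step 12 | (7R,8S)-macrocycle with free ring A phenol and 7-OH, O9 as TBS ether | COc1cc2cc(c1O)Oc1ccc(cc1)/C=C/C(=O)NCCc1c[nH]c3ccc(cc13)O[C@@H](CO[Si](C)(C)C(C)(C)C)[C@@H]2O
F4 | step 9 | methyl (2R)-3-[(tert-butyldimethylsilyl)oxy]-2-{[(trifluoromethyl)sulfonyl]oxy}propanoate | COC(=O)[C@H](OS(=O)(=O)C(F)(F)F)CO[Si](C)(C)C(C)(C)C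
A1 | alternative 1 | methyl coumalate (methyl 2-oxo-2H-pyran-5-carboxylate) | COC(=O)C1=COC(=O)C=C1
A2 | alternative 1 | 2-[3-(ethynyloxy)-5-methoxy-4-{[2-(trimethylsilyl)ethoxy]methoxy}phenyl]-1,3-dioxolane | C#COc1cc(cc(OC)c1OCOCC[Si](C)(C)C)C1OCCO1
A3 | alternative 1 | methyl 4-[5-(1,3-dioxolan-2-yl)-3-methoxy-2-{[2-(trimethylsilyl)ethoxy]methoxy}phenoxy]benzoate | COC(=O)c1ccc(cc1)Oc1cc(cc(OC)c1OCOCC[Si](C)(C)C)C1OCCO1
A4 | alternative 2 | seco (7R,8S) ortho-iodoaniline ether carrying the N-[4-(triethylsilyl)but-3-ynyl] cinnamamide, O7 and O9 as TBS ethers, ring A O4 as SEM ether | COc1cc(cc(c1OCOCC[Si](C)(C)C)Oc1ccc(cc1)/C=C/C(=O)NCCC#C[Si](CC)(CC)CC)[C@@H](O[Si](C)(C)C(C)(C)C)[C@H](CO[Si](C)(C)C(C)(C)C)Oc1ccc(N)c(I)c1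
A5 | alternative 2 | protected (7R,8S)-macrocycle carrying a 2-triethylsilyl indole, O7 and O9 as TBS ethers | COc1cc2cc(c1OCOCC[Si](C)(C)C)Oc1ccc(cc1)/C=C/C(=O)NCCc1c([Si](CC)(CC)CC)[nH]c3ccc(cc13)O[C@@H](CO[Si](C)(C)C(C)(C)C)[C@@H]2O[Si](C)(C)C(C)(C)C
A6 | alternative 3 | seco (7R,8S) ring A C5 phenol carrying the N-(4-fluoro-3-nitrocinnamoyl) serotonin ether, O7 and O9 as TBS ethers, ring A O4 as SEM ether | COc1cc(cc(O)c1OCOCC[Si](C)(C)C)[C@@H](O[Si](C)(C)C(C)(C)C)[C@H](CO[Si](C)(C)C(C)(C)C)Oc1ccc2[nH]cc(CCNC(=O)/C=C/c3ccc(F)c(c3)[N+](=O)[O-])c2c1
A7 | alternative 3 | protected (7R,8S)-macrocycle with a nitro group on ring B ortho to the ether oxygen | COc1cc2cc(c1OCOCC[Si](C)(C)C)Oc1ccc(cc1[N+](=O)[O-])/C=C/C(=O)NCCc1c[nH]c3ccc(cc13)O[C@@H](CO[Si](C)(C)C(C)(C)C)[C@@H]2O[Si](C)(C)C(C)(C)C
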